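The coumarin is cut at C4–C4a, the bond between the pyranone ring and the benzene ring. C4a is the only free arene carbon ortho to the lactone oxygen O1 (the other ortho carbon, C8, carries OMe) and lies para to the C7 ether oxygen, so it is the natural Friedel–Crafts site of an aryl propiolate. A cationic monovalent gold catalyst should therefore close the pyranone ring in one operation on a substrate that already carries the complete side chain. The precursor is the propiolate ester of a 3-alkoxy-2-methoxyphenol whose (5S,6S)-diol, taken from L-tartrate, is masked as its acetonide; the (E)-trisubstituted alkene is set by carboalumination.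

Key step: step 11

Remark on the chemistry: the threo (5S,6S)-diol has the same spatial arrangement as the two carbinol carbons of L-tartaric acid, so both stereocentres are carried from 1 without inversion. The descriptors change from (4R,5R) in 1 to (4S,5S) from 5 onward only because the CIP priorities of the substituents change. Compounds 1, 13 and 15 and all reagents are assumed to be commercial.

Step 1
Reactants: 1 dimethyl (4R,5R)-2,2-dimethyl-1,3-dioxolane-4,5-dicarboxylate
Product: 2 methyl (4R,5S)-5-(hydroxymethyl)-2,2-dimethyl-1,3-dioxolane-4-carboxylate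
Conditions: NaBH4 (0.55 equiv), MeOH, 0 °C
Reagents that add atoms: none
Why: Borohydride reduction of one of two homotopic, alkoxy-activated esters with a limited amount of hydride should stop largely at the hydroxy ester (diol and unreacted 1 are separable), and the two stereocentres are untouched.

Step 2
Reactants: 2 methyl (4R,5S)-5-(hydroxymethyl)-2,2-dimethyl-1,3-dioxolane-4-carboxylate
Product: 3 methyl (4R,5S)-5-({[tert-butyl(dimethyl)silyl]oxy}methyl)-2,2-dimethyl-1,3-dioxolane-4-carboxylate
Conditions: TBSCl, imidazole, DMF, rt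
Reagents that add atoms: tert-butyl(chloro)dimethylsilane, CC(C)(C)[Si](C)(C)Cl
Why: Routine silyl ether protection of the primary alcohol masks it against the Grignard and dehydration steps that follow.

Step 3
Reactants: 3 methyl (4R,5S)-5-({[tert-butyl(dimethyl)silyl]oxy}methyl)-2,2-dimethyl-1,3-dioxolane-4-carboxylate
Product: 4 2-[(4R,5S)-5-({[tert-butyl(dimethyl)silyl]oxy}methyl)-2,2-dimethyl-1,3-dioxolan-4-yl]propan-2-ol
Conditions: MeMgBr (3 equiv), THF, 0 °C → rt
Reagents that add atoms: methylmagnesium bromide, C[Mg]Br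
Why: Double Grignard addition to the ester gives the dimethyl carbinol, which holds all three carbons of the future isopropenyl group; silyl ether and acetonide are inert to the reagent.

Step 4
Reactants: 4 2-[(4R,5S)-5-({[tert-butyl(dimethyl)silyl]oxy}methyl)-2,2-dimethyl-1,3-dioxolan-4-yl]propan-2-ol
Product: 5 tert-butyl(dimethyl){[(4S,5S)-2,2-dimethyl-5-(prop-1-en-2-yl)-1,3-dioxolan-4-yl]methoxy}silane
Conditions: Burgess reagent (Et3N+SO2N−CO2Me), toluene, 60 °C
Reagents that add atoms: none
Why: Burgess dehydration proceeds by syn elimination of the tertiary sulfamate under neutral conditions, and the six methyl hydrogens are statistically and sterically favoured over the single ring C–H next to oxygen, so the isopropenyl group should form without touching a stereocentre.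

Step 5
Reactants: 5 tert-butyl(dimethyl){[(4S,5S)-2,2-dimethyl-5-(prop-1-en-2-yl)-1,3-dioxolan-4-yl]methoxy}silane
Product: 6 [(4S,5S)-2,2-dimethyl-5-(prop-1-en-2-yl)-1,3-dioxolan-4-yl]methanol
Conditions: Bu4NF, THF, 0 °C → rt
Reagents that add atoms: none
Why: Fluoride-mediated desilylation cleaves only the Si–O bond and leaves acetonide and alkene alone.

Step 6
Reactants: 6 [(4S,5S)-2,2-dimethyl-5-(prop-1-en-2-yl)-1,3-dioxolan-4-yl]methanol
Product: 8 {3-[(4S,5S)-2,2-dimethyl-5-(prop-1-en-2-yl)-1,3-dioxolan-4-yl]prop-1-yn-1-yl}(trimethyl)silane, via primary triflate 7 (not isolated)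
Conditions: Tf2O, 2,6-lutidine, CH2Cl2, −78 °C; then LiC≡CSiMe3 (3.5 equiv, from Me3SiC≡CH and n-BuLi), THF–DMPU, −78 → −20 °C
Reagents that add atoms: lithium (trimethylsilyl)acetylide, [Li+].[C-]#C[Si](C)(C)C, made in the flask from ethynyl(trimethyl)silane, C#C[Si](C)(C)C; trifluoromethanesulfonic anhydride, O=S(=O)(OS(=O)(=O)C(F)(F)F)C(F)(F)F (atoms retained only in 7)
Why: Triflation followed by SN2 alkynylation with a lithium acetylide in a dipolar cosolvent is the established way to form a C–C bond at a primary carbon β to an acetal oxygen, where halides and tosylates are sluggish; the excess acetylide takes up the lutidinium salt and the stereocentres are not involved.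

Step 7
Reactants: 8 {3-[(4S,5S)-2,2-dimethyl-5-(prop-1-en-2-yl)-1,3-dioxolan-4-yl]prop-1-yn-1-yl}(trimethyl)silane
Product: 9 (4S,5S)-2,2-dimethyl-4-(prop-1-en-2-yl)-5-(prop-2-yn-1-yl)-1,3-dioxolane
Conditions: K2CO3 (cat.), MeOH, rt
Reagents that add atoms: none
Why: Base-catalysed methanolysis of the C(sp)–Si bond (protodesilylation) frees the terminal alkyne, and nothing else in the molecule is base-labile.

Step 8
Reactants: 9 (4S,5S)-2,2-dimethyl-4-(prop-1-en-2-yl)-5-(prop-2-yn-1-yl)-1,3-dioxolane
Product: 12 (2E)-4-[(4S,5S)-2,2-dimethyl-5-(prop-1-en-2-yl)-1,3-dioxolan-4-yl]-3-methylbut-2-en-1-ol, via alkenyl(dimethyl)alane 10 (not isolated), via lithium alkenyl(butyl)dimethylaluminate 11 (not isolated)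
Conditions: Me3Al (2.5 equiv), Cp2ZrCl2 (0.3 equiv), CH2Cl2, 0 °C → rt; volatiles removed; n-BuLi, THF, −78 → 0 °C; (CH2O)n, 0 °C → rt
Reagents that add atoms: trimethylaluminium, C[Al](C)C; formaldehyde (as paraformaldehyde), C=O; n-butyllithium, [Li]CCCC (atoms retained only in 11)
Why: Negishi zirconium-catalysed carboalumination adds Me–Al syn across the terminal alkyne with methyl on the internal carbon, and the derived aluminate attacks formaldehyde with retention, which fixes the (E)-trisubstituted allylic alcohol; the 1,1-disubstituted isopropenyl alkene is inert to this system.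

Step 9
Reactants: 12 (2E)-4-[(4S,5S)-2,2-dimethyl-5-(prop-1-en-2-yl)-1,3-dioxolan-4-yl]-3-methylbut-2-en-1-ol; 13 2-methoxybenzene-1,3-diol
Product: 14 3-({(2E)-4-[(4S,5S)-2,2-dimethyl-5-(prop-1-en-2-yl)-1,3-dioxolan-4-yl]-3-methylbut-2-en-1-yl}oxy)-2-methoxyphenol
Conditions: 13 (3 equiv), PPh3, DIAD, THF, 0 °C → rt
Reagents that add atoms: none
Why: Mitsunobu etherification displaces the primary allylic oxyphosphonium by the phenoxide in an SN2 sense (SN2' would require attack at a fully substituted carbon), and the excess of the symmetric diol, whose two hydroxyls are equivalent, suppresses double alkylation.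

Step 10
Reactants: 14 3-({(2E)-4-[(4S,5S)-2,2-dimethyl-5-(prop-1-en-2-yl)-1,3-dioxolan-4-yl]-3-methylbut-2-en-1-yl}oxy)-2-methoxyphenol; 15 prop-2-ynoic acid
Product: 16 2-methoxy-3-({(2E)-4-[(4S,5S)-2,2-dimethyl-5-(prop-1-en-2-yl)-1,3-dioxolan-4-yl]-3-methylbut-2-en-1-yl}oxy)phenyl prop-2-ynoate
Conditions: DCC, DMAP (2 mol %), CH2Cl2, −20 → 0 °C
Reagents that add atoms: none
Why: Carbodiimide (Steglich-type) esterification of the only free hydroxyl at low temperature with minimal nucleophilic catalyst avoids conjugate addition to the propiolate and installs the alkyne only after all basic and phosphine-based steps are over.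

Step 11
Reactants: 16 2-methoxy-3-({(2E)-4-[(4S,5S)-2,2-dimethyl-5-(prop-1-en-2-yl)-1,3-dioxolan-4-yl]-3-methylbut-2-en-1-yl}oxy)phenyl prop-2-ynoate
Product: 17 7-({(2E)-4-[(4S,5S)-2,2-dimethyl-5-(prop-1-en-2-yl)-1,3-dioxolan-4-yl]-3-methylbut-2-en-1-yl}oxy)-8-methoxy-2H-chromen-2-one
Conditions: [(2-biphenylyl)(t-Bu)2P]Au(NCMe)SbF6 (3 mol %), CH2Cl2, rt
Reagents that add atoms: none
Why: The cationic monovalent gold complex binds the electron-poor alkyne of 16, and the aryl carbon that is ortho to the ester oxygen and para to the allyloxy oxygen attacks the terminal alkyne carbon anti to gold; the resulting vinyl-gold arenium ion rearomatises and is protodeaurated, which forms C4–C4a and releases the catalyst. The closest known reaction type is the gold-catalysed intramolecular hydroarylation (Friedel–Crafts alkenylation) of aryl alkynoates to coumarins. The pyranone ring closes in the 6-endo-dig mode and no stereocentre is created, the acetonide stereocentres and the E alkene being spectators. The step needs regioselectivity, secured because the second ortho position carries the methoxy group and the attacking carbon is activated by the para ether oxygen, and chemoselectivity for the alkyne over the two alkenes, secured by the alkynophilicity of gold and the distance of the alkenes from the alkyne. A preformed, silver-free catalyst in neutral CH2Cl2 at room temperature generates no Brønsted acid, so the acetonide and the allylic aryl ether should survive.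

Step 12
Reactants: 17 7-({(2E)-4-[(4S,5S)-2,2-dimethyl-5-(prop-1-en-2-yl)-1,3-dioxolan-4-yl]-3-methylbut-2-en-1-yl}oxy)-8-methoxy-2H-chromen-2-one
Product: 18 7-{[(2E,5S,6S)-5,6-dihydroxy-3,7-dimethylocta-2,7-dien-1-yl]oxy}-8-methoxy-2H-chromen-2-one
Conditions: AcOH–H2O (4:1), 45 °C
Reagents that add atoms: none
Why: Acid-catalysed acetal hydrolysis in weakly acidic aqueous acetic acid frees the diol without breaking a bond to either stereocentre, and the mild acid should leave the allylic aryl ether, the allylic alcohol and the lactone intact.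

Compound list
1 | dimethyl (4R,5R)-2,2-dimethyl-1,3-dioxolane-4,5-dicarboxylate | COC(=O)[C@@H]1OC(C)(C)O[C@H]1C(=O)OC | starting material
2 | methyl (4R,5S)-5-(hydroxymethyl)-2,2-dimethyl-1,3-dioxolane-4-carboxylate | COC(=O)[C@@H]1OC(C)(C)O[C@H]1CO | intermediate
3 | methyl (4R,5S)-5-({[tert-butyl(dimethyl)silyl]oxy}methyl)-2,2-dimethyl-1,3-dioxolane-4-carboxylate | COC(=O)[C@@H]1OC(C)(C)O[C@H]1CO[Si](C)(C)C(C)(C)C | intermediate
4 | 2-[(4R,5S)-5-({[tert-butyl(dimethyl)silyl]oxy}methyl)-2,2-dimethyl-1,3-dioxolan-4-yl]propan-2-ol | CC(C)(O)[C@@H]1OC(C)(C)O[C@H]1CO[Si](C)(C)C(C)(C)C | intermediate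
5 | tert-butyl(dimethyl){[(4S,5S)-2,2-dimethyl-5-(prop-1-en-2-yl)-1,3-dioxolan-4-yl]methoxy}silane | C=C(C)[C@@H]1OC(C)(C)O[C@H]1CO[Si](C)(C)C(C)(C)C | intermediate
6 | [(4S,5S)-2,2-dimethyl-5-(prop-1-en-2-yl)-1,3-dioxolan-4-yl]methanol | C=C(C)[C@@H]1OC(C)(C)O[C@H]1CO | intermediate
7 | [(4S,5S)-2,2-dimethyl-5-(prop-1-en-2-yl)-1,3-dioxolan-4-yl]methyl trifluoromethanesulfonate | C=C(C)[C@@H]1OC(C)(C)O[C@H]1COS(=O)(=O)C(F)(F)F | intermediate
8 | {3-[(4S,5S)-2,2-dimethyl-5-(prop-1-en-2-yl)-1,3-dioxolan-4-yl]prop-1-yn-1-yl}(trimethyl)silane | C=C(C)[C@@H]1OC(C)(C)O[C@H]1CC#C[Si](C)(C)C | intermediate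
9 | (4S,5S)-2,2-dimethyl-4-(prop-1-en-2-yl)-5-(prop-2-yn-1-yl)-1,3-dioxolane | C=C(C)[C@@H]1OC(C)(C)O[C@H]1CC#C | intermediate
10 | {(1E)-3-[(4S,5S)-2,2-dimethyl-5-(prop-1-en-2-yl)-1,3-dioxolan-4-yl]-2-methylprop-1-en-1-yl}(dimethyl)alumane | C=C(C)[C@@H]1OC(C)(C)O[C@H]1C/C(C)=C/[Al](C)C | intermediate
11 | lithium butyl{(1E)-3-[(4S,5S)-2,2-dimethyl-5-(prop-1-en-2-yl)-1,3-dioxolan-4-yl]-2-methylprop-1-en-1-yl}dimethylaluminate | C=C(C)[C@@H]1OC(C)(C)O[C@H]1C/C(C)=C/[Al-](C)(C)CCCC.[Li+] | intermediate
12 | (2E)-4-[(4S,5S)-2,2-dimethyl-5-(prop-1-en-2-yl)-1,3-dioxolan-4-yl]-3-methylbut-2-en-1-ol | C=C(C)[C@@H]1OC(C)(C)O[C@H]1C/C(C)=C/CO | intermediate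
13 | 2-methoxybenzene-1,3-diol | COc1c(O)cccc1O | starting material
14 | 3-({(2E)-4-[(4S,5S)-2,2-dimethyl-5-(prop-1-en-2-yl)-1,3-dioxolan-4-yl]-3-methylbut-2-en-1-yl}oxy)-2-methoxyphenol | C=C(C)[C@@H]1OC(C)(C)O[C@H]1C/C(C)=C/COc1cccc(O)c1OC | intermediate
15 | prop-2-ynoic acid | C#CC(=O)O | starting material
16 | 2-methoxy-3-({(2E)-4-[(4S,5S)-2,2-dimethyl-5-(prop-1-en-2-yl)-1,3-dioxolan-4-yl]-3-methylbut-2-en-1-yl}oxy)phenyl prop-2-ynoate | C=C(C)[C@@H]1OC(C)(C)O[C@H]1C/C(C)=C/COc1cccc(OC(=O)C#C)c1OC | intermediate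
17 | 7-({(2E)-4-[(4S,5S)-2,2-dimethyl-5-(prop-1-en-2-yl)-1,3-dioxolan-4-yl]-3-methylbut-2-en-1-yl}oxy)-8-methoxy-2H-chromen-2-one | C=C(C)[C@@H]1OC(C)(C)O[C@H]1C/C(C)=C/COc1ccc2ccc(=O)oc2c1OC | intermediate
18 | 7-{[(2E,5S,6S)-5,6-dihydroxy-3,7-dimethylocta-2,7-dien-1-yl]oxy}-8-methoxy-2H-chromen-2-one | C=C(C)[C@H](O)[C@@H](O)C/C(C)=C/COc1ccc2ccc(=O)oc2c1OC | target

Total step count: 12. Longest linear sequence: 12 steps (1 → 18); 13 and 15 enter as purchased materials.

Steps most likely to fail

Step 11. The ring closure may fail through ionisation of the allylic aryl ether by the Lewis-acidic gold centre, through sequestration of the catalyst as a gold acetylide of the terminal alkyne, or through premature loss of the acetonide. The fallback sets out from phenol 14 and returns at coumarin 17, and builds the pyranone by C3=C4 olefination and lactonisation instead of C4–C4a arylation. Casnati–Skattebøl ortho-formylation of 14 (MgCl2, Et3N, paraformaldehyde, MeCN, reflux) can only occur at the one free ortho carbon and should give 4-({(2E)-4-[(4S,5S)-2,2-dimethyl-5-(prop-1-en-2-yl)-1,3-dioxolan-4-yl]-3-methylbut-2-en-1-yl}oxy)-2-hydroxy-3-methoxybenzaldehyde F1. Z-selective Still–Gennari olefination of this aldehyde with (CF3CH2O)2P(O)CH2CO2Me, KN(SiMe3)2 (2.2 equiv) and 18-crown-6 in THF (−78 °C → rt) should give methyl (2Z)-3-[4-({(2E)-4-[(4S,5S)-2,2-dimethyl-5-(prop-1-en-2-yl)-1,3-dioxolan-4-yl]-3-methylbut-2-en-1-yl}oxy)-2-hydroxy-3-methoxyphenyl]prop-2-enoate F2, whose phenoxide should lactonise in the flask with loss of methoxide to give 17.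

Step 8. The methylalumination may fail through opening of the acetonide by trimethylaluminium, or through slow and poorly regioselective addition when the acetal oxygens tie up the aluminium reagent. The fallback sets out from alkyne 9 and returns at allylic alcohol 12, and sets the alkene geometry by hydroalumination and cuprate coupling instead. Deprotonation of 9 with n-BuLi and addition to paraformaldehyde (THF, −78 °C → rt) should give 4-[(4S,5S)-2,2-dimethyl-5-(prop-1-en-2-yl)-1,3-dioxolan-4-yl]but-2-yn-1-ol F3. Alkoxide-directed trans-hydroalumination with NaAlH2(OCH2CH2OMe)2 (THF, 0 °C) and iodinolysis with I2 at −78 °C should give (2Z)-4-[(4S,5S)-2,2-dimethyl-5-(prop-1-en-2-yl)-1,3-dioxolan-4-yl]-3-iodobut-2-en-1-ol F4. Coupling of this iodide with excess Me2CuLi (Et2O, 0 °C) replaces iodine by methyl with retention and should give 12.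

Step 4. The dehydration may fail through elimination toward the ring C–H (enol ether formation) or through ionisation of the tertiary sulfamate followed by rearrangement. The fallback sets out from ester 3 and returns at alkene 5, and makes the alkene by carbonyl methylenation, where no regiochemical choice exists. Treatment of 3 with MeNH(OMe)·HCl and i-PrMgCl (THF, −20 °C) should give the Weinreb amide (4R,5S)-5-({[tert-butyl(dimethyl)silyl]oxy}methyl)-N-methoxy-N,2,2-trimethyl-1,3-dioxolane-4-carboxamide F5. MeMgBr (THF, 0 °C) should then give 1-[(4R,5S)-5-({[tert-butyl(dimethyl)silyl]oxy}methyl)-2,2-dimethyl-1,3-dioxolan-4-yl]ethan-1-one F6. Wittig methylenation of this ketone with Ph3P=CH2 (from Ph3PCH3Br and KOt-Bu, THF, 0 °C) should give 5.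

Further compounds
F1 | step 11 | 4-({(2E)-4-[(4S,5S)-2,2-dimethyl-5-(prop-1-en-2-yl)-1,3-dioxolan-4-yl]-3-methylbut-2-en-1-yl}oxy)-2-hydroxy-3-methoxybenzaldehyde | C=C(C)[C@@H]1OC(C)(C)O[C@H]1C/C(C)=C/COc1ccc(C=O)c(O)c1OC
F2 | step 11 | methyl (2Z)-3-[4-({(2E)-4-[(4S,5S)-2,2-dimethyl-5-(prop-1-en-2-yl)-1,3-dioxolan-4-yl]-3-methylbut-2-en-1-yl}oxy)-2-hydroxy-3-methoxyphenyl]prop-2-enoate | C=C(C)[C@@H]1OC(C)(C)O[C@H]1C/C(C)=C/COc1ccc(/C=C\C(=O)OC)c(O)c1OC
F3 | step 8 | 4-[(4S,5S)-2,2-dimethyl-5-(prop-1-en-2-yl)-1,3-dioxolan-4-yl]but-2-yn-1-ol | C=C(C)[C@@H]1OC(C)(C)O[C@H]1CC#CCO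
F4 | step 8 | (2Z)-4-[(4S,5S)-2,2-dimethyl-5-(prop-1-en-2-yl)-1,3-dioxolan-4-yl]-3-iodobut-2-en-1-ol | C=C(C)[C@@H]1OC(C)(C)O[C@H]1C/C(I)=C/CO
F5 | step 4 | (4R,5S)-5-({[tert-butyl(dimethyl)silyl]oxy}methyl)-N-methoxy-N,2,2-trimethyl-1,3-dioxolane-4-carboxamide | CON(C)C(=O)[C@@H]1OC(C)(C)O[C@H]1CO[Si](C)(C)C(C)(C)C
F6 | step 4 | 1-[(4R,5S)-5-({[tert-butyl(dimethyl)silyl]oxy}methyl)-2,2-dimethyl-1,3-dioxolan-4-yl]ethan-1-one | CC(=O)[C@@H]1OC(C)(C)O[C@H]1CO[Si](C)(C)C(C)(C)C
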